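**Retrosynthetic overview**
1. The C4 side chain (as the dioxolane-masked 3-oxopent-1-en-2-yl cuprate) is added last to a bicyclo[3.1.0]hex-3-en-2-one, anti to the cyclopropane; the C2 oxygen is then removed through the enol triflate, which leaves the C2=C3 double bond of the target.
2. That enone comes by carbonyl transposition from a 4-methoxybicyclo[3.1.0]hex-3-en-2-one. This is disconnected photochemically (type A cyclohexadienone rearrangement) at the bond between the future olefinic C2 and the methyl-bearing bridgehead C1, and at the cyclopropane bond C5–C6, back to a 3-methoxy-2,4,5-trimethyl-4-pyranonylcyclohexa-2,5-dienone.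
3. Enabling feature: in the dienone the C1 carbonyl is cross-conjugated with C2=C3 and C5=C6, so the β-carbons C3 and C5 sit 1,3 across the sp3 carbon C4 that already carries the methyl and pyranone groups. The C3 methoxy group steers the shift of C4 and later serves as the removable oxygen.
4. The dienone comes from dearomatisation: asymmetric Birch reduction–methylation of a 2-methoxy-3,6-dimethylbenzamide (from 2,5-dimethylanisole) sets the quaternary stereocentre, the pyranone is built on the derived ethyl ketone, and the doubly allylic CH2 is oxidised.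
5. Ring order: benzene ring (bought, then dearomatised) → pyranone ring → five- and three-membered carbocycles together in the photochemical step.

Key step: step 9

Assumption: the route is written for the auxiliary enantiomer that gives the (1S) epimer 8 as the major product of the reductive methylation, diastereoselection being expected by analogy with 2-methoxybenzamides; 8 and its C1 epimer are diastereomers and are separated at that stage.

**Route**

Step 1
Reactants: 1 2,5-dimethylanisole
Product: 3 2-methoxy-3,6-dimethylbenzoic acid, via aryllithium 2 (not isolated)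
Conditions: n-BuLi, TMEDA, Et2O, rt; CO2 (solid), −78 °C; aq. HCl
Reagents that add atoms: carbon dioxide, O=C=O
Why: Directed ortho-metalation: the methoxy group directs lithiation to its only free ortho position and the aryllithium is carboxylated.

Step 2
Reactants: 3 2-methoxy-3,6-dimethylbenzoic acid; 4 2-(methoxymethyl)pyrrolidine (the enantiomer that delivers the (1S) product 8 in step 3)
Product: 6 (2-methoxy-3,6-dimethylphenyl)[2-(methoxymethyl)pyrrolidin-1-yl]methanone, via acid chloride 5 (not isolated)
Conditions: (COCl)2, DMF (cat.), CH2Cl2, 0 °C to rt; then 4, Et3N, CH2Cl2, 0 °C to rt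
Reagents that add atoms: none
Why: Acyl chloride formation followed by amidation with the secondary amine installs the proline-derived auxiliary without touching its stereocentre.

Step 3
Reactants: 6 (2-methoxy-3,6-dimethylphenyl)[2-(methoxymethyl)pyrrolidin-1-yl]methanone
Product: 8 [(1S)-2-methoxy-1,3,6-trimethylcyclohexa-2,5-dien-1-yl][2-(methoxymethyl)pyrrolidin-1-yl]methanone, via potassium enolate 7 (not isolated)
Conditions: K (2.2 equiv), liquid NH3/THF, t-BuOH (1 equiv), −78 °C; then MeI, −78 °C to rt
Reagents that add atoms: iodomethane, CI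
Why: Birch reduction–alkylation: two-electron reduction with protonation at C4 gives the chelated amide enolate 7, which should be methylated at C1 on the face left open by the methoxymethyl arm of the auxiliary (auxiliary control of the new quaternary stereocentre), the minor C1 epimer being removed as a diastereomer.

Step 4
Reactants: 8 [(1S)-2-methoxy-1,3,6-trimethylcyclohexa-2,5-dien-1-yl][2-(methoxymethyl)pyrrolidin-1-yl]methanone
Product: 10 1-[(1S)-2-methoxy-1,3,6-trimethylcyclohexa-2,5-dien-1-yl]propan-1-one, via lithium hemiaminal 9 (not isolated)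
Conditions: EtLi, THF, −78 to 0 °C; H2O
Reagents that add atoms: ethyllithium, [Li]CC
Why: Nucleophilic acyl substitution of a tertiary amide by an organolithium: the tetrahedral lithium alkoxide 9 is stable until work-up, so no second addition should occur, and its collapse gives the ketone and frees the auxiliary without touching the quaternary centre.

Step 5
Reactants: 10 1-[(1S)-2-methoxy-1,3,6-trimethylcyclohexa-2,5-dien-1-yl]propan-1-one
Product: 11 trimethyl{[(1Z)-1-[(1S)-2-methoxy-1,3,6-trimethylcyclohexa-2,5-dien-1-yl]prop-1-en-1-yl]oxy}silane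
Conditions: Me3SiOTf, Et3N, CH2Cl2, 0 °C
Reagents that add atoms: trimethylsilyl trifluoromethanesulfonate, C[Si](C)(C)OS(=O)(=O)C(F)(F)F
Why: Silyl enol ether formation by soft enolisation at the only enolisable position should give the (Z)-enol ether, the amine base keeping the ring enol ether intact.

Step 6
Reactants: 11 trimethyl{[(1Z)-1-[(1S)-2-methoxy-1,3,6-trimethylcyclohexa-2,5-dien-1-yl]prop-1-en-1-yl]oxy}silane
Product: 13 4-hydroxy-6-[(1S)-2-methoxy-1,3,6-trimethylcyclohexa-2,5-dien-1-yl]-3,5-dimethyl-2H-pyran-2-one, via acyl chloride 12 (not isolated)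
Conditions: ClC(O)CH(CH3)C(O)Cl, 2,6-di-tert-butyl-4-methylpyridine, Et2O, −78 °C to rt; cold pH 7 buffer
Reagents that add atoms: 2-methylpropanedioyl dichloride, CC(C(=O)Cl)C(=O)Cl
Why: Pyranone annulation of a silyl enol ether with a malonyl dichloride: C-acylation gives 12, whose enolised ketone oxygen closes onto the second acyl chloride (lactonisation) to give the 4-hydroxy-2-pyranone on the quaternary carbon.

Step 7
Reactants: 13 4-hydroxy-6-[(1S)-2-methoxy-1,3,6-trimethylcyclohexa-2,5-dien-1-yl]-3,5-dimethyl-2H-pyran-2-one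
Product: 14 2-methoxy-6-[(1S)-2-methoxy-1,3,6-trimethylcyclohexa-2,5-dien-1-yl]-3,5-dimethyl-4H-pyran-4-one
Conditions: MeOTf, 2,6-di-tert-butyl-4-methylpyridine, CH2Cl2, 0 °C to rt
Reagents that add atoms: methyl trifluoromethanesulfonate, COS(=O)(=O)C(F)(F)F
Why: Regioselective O-methylation: the hard methylating agent should attack the lactone carbonyl oxygen of the neutral hydroxypyranone and proton loss then gives the 2-methoxy-4-pyranone, the hindered pyridine taking up the acid so that the ring enol ether survives.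

Step 8
Reactants: 14 2-methoxy-6-[(1S)-2-methoxy-1,3,6-trimethylcyclohexa-2,5-dien-1-yl]-3,5-dimethyl-4H-pyran-4-one
Product: 15 (4S)-3-methoxy-4-(6-methoxy-3,5-dimethyl-4-oxo-4H-pyran-2-yl)-2,4,5-trimethylcyclohexa-2,5-dien-1-one
Conditions: (C5H5NH)2Cr2O7, t-BuOOH, Celite, benzene, rt
Reagents that add atoms: tert-butyl hydroperoxide, CC(C)(C)OO
Why: Allylic oxidation: hydrogen abstraction at the doubly allylic CH2 and oxygenation by the hydroperoxide under chromium mediation (hexavalent chromium is regenerated by the peroxide) should give the cross-conjugated dienone with the quaternary stereocentre untouched.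

Step 9
Reactants: 15 (4S)-3-methoxy-4-(6-methoxy-3,5-dimethyl-4-oxo-4H-pyran-2-yl)-2,4,5-trimethylcyclohexa-2,5-dien-1-one
Product: 17 (1R,5S,6S)-4-methoxy-6-(6-methoxy-3,5-dimethyl-4-oxo-4H-pyran-2-yl)-3,5,6-trimethylbicyclo[3.1.0]hex-3-en-2-one (pyranone exo and 6-methyl endo), via oxyallyl zwitterion 16 (not isolated)
Conditions: hν (366 nm), degassed benzene (about 0.01 M), rt
Reagents that add atoms: none
Why: n→π* excitation of the cross-conjugated dienone at 366 nm (a wavelength the pyranone does not absorb) and intersystem crossing give the triplet, in which the β-carbons C3 and C5 bond across the sp3 carbon C4 to give the oxyallyl zwitterion 16, and C4 then shifts from C3 to C6 in a suprafacial [1,4]-sigmatropic step. The closest known reaction type is the type A (lumiketone) photorearrangement of 4,4-disubstituted 3-methoxycyclohexa-2,5-dienones. The C3–C5 bond closes the five-membered ring by 1,3-bonding of the two enone β-termini, which contracts the six-membered ring, and the C4–C6 bond closes the final three-membered ring by the sigmatropic walk of C4. The two bridgehead centres are necessarily cis on the five-membered ring and C4 migrates with inversion, so its endo substituent stays endo and the C4 stereocentre of 15 alone fixes all three new centres through the face toward which C4 tilts. The step needs cleavage of C4–C3 and not C4–C5, which the C3 methoxy group secures by stabilising the positive charge that develops at C3 (the product is a vinylogous ester). It also needs C4 to tilt toward its methyl face, expected because the bulky ortho-disubstituted pyranone avoids the endo position over the oxyallyl ring, and it needs the product to survive, which irradiation at 366 nm, where 17 absorbs only weakly, should ensure.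

Step 10
Reactants: 17 (1R,5S,6S)-4-methoxy-6-(6-methoxy-3,5-dimethyl-4-oxo-4H-pyran-2-yl)-3,5,6-trimethylbicyclo[3.1.0]hex-3-en-2-one
Product: 19 (1S,5S,6S)-6-(6-methoxy-3,5-dimethyl-4-oxo-4H-pyran-2-yl)-1,3,6-trimethylbicyclo[3.1.0]hex-3-en-2-one, via allylic alcohol 18 (not isolated)
Conditions: i-Bu2AlH, CH2Cl2, −78 °C; then 1 M HCl, THF, 0 °C
Reagents that add atoms: water, O
Why: Stork–Danheiser-type carbonyl transposition: 1,2-hydride reduction of the vinylogous ester carbonyl (exo face, a stereocentre of no consequence) and acid hydrolysis of the hydroxy enol ether with loss of water and methanol place the carbonyl on the former methoxy carbon, while the pyranone carbonyl should not be reduced at −78 °C.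

Step 11
Reactants: 20 pent-1-en-3-one
Product: 22 2-(1,2-dibromoethyl)-2-ethyl-1,3-dioxolane (racemic), via dibromoketone 21 (not isolated)
Conditions: Br2, CH2Cl2, 0 °C; then HOCH2CH2OH, p-TsOH (cat.), benzene, reflux, azeotropic removal of water
Reagents that add atoms: bromine, BrBr; ethane-1,2-diol, OCCO
Why: Electrophilic bromine addition to the enone and acid-catalysed ketalisation of the alpha-bromo ketone; the CHBr centre is racemic and is destroyed in step 12.

Step 12
Reactants: 22 2-(1,2-dibromoethyl)-2-ethyl-1,3-dioxolane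
Product: 23 2-(1-bromoethenyl)-2-ethyl-1,3-dioxolane
Conditions: t-BuOK, THF, 0 °C to rt
Reagents that add atoms: none
Why: E2 dehydrobromination: the base removes the hydrogen next to the ketal carbon with loss of the primary bromide to give the 1-bromovinyl ketal.

Step 13
Reactants: 19 (1S,5S,6S)-6-(6-methoxy-3,5-dimethyl-4-oxo-4H-pyran-2-yl)-1,3,6-trimethylbicyclo[3.1.0]hex-3-en-2-one; 23 2-(1-bromoethenyl)-2-ethyl-1,3-dioxolane
Product: 27 (1S,4R,5S,6S)-4-[1-(2-ethyl-1,3-dioxolan-2-yl)ethenyl]-6-(6-methoxy-3,5-dimethyl-4-oxo-4H-pyran-2-yl)-1,3,6-trimethylbicyclo[3.1.0]hex-2-en-2-yl trifluoromethanesulfonate, via vinyllithium 24 (not isolated), via lithium cuprate 25 (not isolated), via lithium enolate 26 (not isolated)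
Conditions: 23, t-BuLi (2 equiv per bromide), Et2O, −78 °C; CuI (0.5 equiv per vinyllithium), −78 to −40 °C; 19, −78 °C; then ArNTf2 (Ar = 5-chloropyridin-2-yl), THF, −78 to 0 °C
Reagents that add atoms: N-(5-chloropyridin-2-yl)-1,1,1-trifluoro-N-(trifluoromethylsulfonyl)methanesulfonamide, FC(F)(F)S(=O)(=O)N(c1ccc(Cl)cn1)S(=O)(=O)C(F)(F)F
Why: Bromine–lithium exchange and cuprate formation, then conjugate addition to the enone on the face opposite the cyclopropane (its endo methyl group covers the other face), should set C4, and the regiodefined enolate 26 is trapped on oxygen as the enol triflate (cuprate conjugate addition with enolate triflation).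

Step 14
Reactants: 27 (1S,4R,5S,6S)-4-[1-(2-ethyl-1,3-dioxolan-2-yl)ethenyl]-6-(6-methoxy-3,5-dimethyl-4-oxo-4H-pyran-2-yl)-1,3,6-trimethylbicyclo[3.1.0]hex-2-en-2-yl trifluoromethanesulfonate
Product: 29 2-methoxy-3,5-dimethyl-6-[(1S,4R,5R,6S)-1,3,6-trimethyl-4-(3-oxopent-1-en-2-yl)bicyclo[3.1.0]hex-2-en-6-yl]-4H-pyran-4-one (CNP0260557.1), via dioxolane 28 (not isolated)
Conditions: Pd(OAc)2 (5 mol %), PPh3, n-Bu3N, HCO2H, DMF, 60 °C; then 1 M HCl, THF, rt
Reagents that add atoms: water, O
Why: Palladium-catalysed formate reduction of the enol triflate (oxidative addition to zerovalent palladium, hydride transfer from formate, reductive elimination) replaces C–O by C–H without moving the double bond, and mild aqueous acid then hydrolyses the dioxolane to the enone; no stereocentre is affected.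

**Compound list**
1 | 2,5-dimethylanisole | COc1cc(C)ccc1C | starting material
2 | (2-methoxy-3,6-dimethylphenyl)lithium | [Li]c1c(OC)c(C)ccc1C | intermediate
3 | 2-methoxy-3,6-dimethylbenzoic acid | OC(=O)c1c(OC)c(C)ccc1C | intermediate
4 | 2-(methoxymethyl)pyrrolidine (one enantiomer; hand of the auxiliary not drawn here or in 6–9) | COCC1CCCN1 | starting material
5 | 2-methoxy-3,6-dimethylbenzoyl chloride | ClC(=O)c1c(OC)c(C)ccc1C | intermediate
6 | (2-methoxy-3,6-dimethylphenyl)[2-(methoxymethyl)pyrrolidin-1-yl]methanone | COCC1CCCN1C(=O)c1c(OC)c(C)ccc1C | intermediate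
7 | potassium [2-(methoxymethyl)pyrrolidin-1-yl](2-methoxy-3,6-dimethylcyclohexa-2,5-dien-1-ylidene)methanolate | [K+].[O-]C(=C1C(OC)=C(C)CC=C1C)N1CCCC1COC | intermediate
8 | [(1S)-2-methoxy-1,3,6-trimethylcyclohexa-2,5-dien-1-yl][2-(methoxymethyl)pyrrolidin-1-yl]methanone | C1C(C)=C(OC)[C@@](C)(C(=O)N2CCCC2COC)C(C)=C1 | intermediate
9 | lithium 1-[(1S)-2-methoxy-1,3,6-trimethylcyclohexa-2,5-dien-1-yl]-1-[2-(methoxymethyl)pyrrolidin-1-yl]propan-1-olate (carbinol centre undefined) | C1C(C)=C(OC)[C@@](C)(C(O[Li])(CC)N2CCCC2COC)C(C)=C1 | intermediate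
10 | 1-[(1S)-2-methoxy-1,3,6-trimethylcyclohexa-2,5-dien-1-yl]propan-1-one | C1C(C)=C(OC)[C@@](C)(C(=O)CC)C(C)=C1 | intermediate
11 | trimethyl{[(1Z)-1-[(1S)-2-methoxy-1,3,6-trimethylcyclohexa-2,5-dien-1-yl]prop-1-en-1-yl]oxy}silane | C1C(C)=C(OC)[C@@](C)(/C(O[Si](C)(C)C)=C/C)C(C)=C1 | intermediate
12 | 5-[(1S)-2-methoxy-1,3,6-trimethylcyclohexa-2,5-dien-1-yl]-2,4-dimethyl-3,5-dioxopentanoyl chloride (C2 and C4 undefined) | C1C(C)=C(OC)[C@@](C)(C(=O)C(C)C(=O)C(C)C(Cl)=O)C(C)=C1 | intermediate
13 | 4-hydroxy-6-[(1S)-2-methoxy-1,3,6-trimethylcyclohexa-2,5-dien-1-yl]-3,5-dimethyl-2H-pyran-2-one | C1C(C)=C(OC)[C@@](C)(c2oc(=O)c(C)c(O)c2C)C(C)=C1 | intermediate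
14 | 2-methoxy-6-[(1S)-2-methoxy-1,3,6-trimethylcyclohexa-2,5-dien-1-yl]-3,5-dimethyl-4H-pyran-4-one | C1C(C)=C(OC)[C@@](C)(c2oc(OC)c(C)c(=O)c2C)C(C)=C1 | intermediate
15 | (4S)-3-methoxy-4-(6-methoxy-3,5-dimethyl-4-oxo-4H-pyran-2-yl)-2,4,5-trimethylcyclohexa-2,5-dien-1-one | O=C1C(C)=C(OC)[C@@](C)(c2oc(OC)c(C)c(=O)c2C)C(C)=C1 | intermediate
16 | bicyclic oxyallyl zwitterion (cyclopropane across the former C3–C4–C5, apex methyl endo, pyranone exo) | [O-]C1=C[C@@]2(C)[C@](C)(c3oc(OC)c(C)c(=O)c3C)[C@@]2(OC)[C+]1C | intermediate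
17 | (1R,5S,6S)-4-methoxy-6-(6-methoxy-3,5-dimethyl-4-oxo-4H-pyran-2-yl)-3,5,6-trimethylbicyclo[3.1.0]hex-3-en-2-one | O=C1C(C)=C(OC)[C@@]2(C)[C@@H]1[C@]2(C)c3oc(OC)c(C)c(=O)c3C | intermediate
18 | (1R,2S,5S,6S)-4-methoxy-6-(6-methoxy-3,5-dimethyl-4-oxo-4H-pyran-2-yl)-3,5,6-trimethylbicyclo[3.1.0]hex-3-en-2-ol | O[C@@H]1C(C)=C(OC)[C@@]2(C)[C@@H]1[C@]2(C)c3oc(OC)c(C)c(=O)c3C | intermediate
19 | (1S,5S,6S)-6-(6-methoxy-3,5-dimethyl-4-oxo-4H-pyran-2-yl)-1,3,6-trimethylbicyclo[3.1.0]hex-3-en-2-one | O=C1C(C)=C[C@@H]2[C@@]1(C)[C@@]2(C)c3oc(OC)c(C)c(=O)c3C | intermediate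
20 | pent-1-en-3-one | C=CC(=O)CC | starting material
21 | 1,2-dibromopentan-3-one (racemic) | BrCC(Br)C(=O)CC | intermediate
22 | 2-(1,2-dibromoethyl)-2-ethyl-1,3-dioxolane (racemic) | BrCC(Br)C1(CC)OCCO1 | intermediate
23 | 2-(1-bromoethenyl)-2-ethyl-1,3-dioxolane | C=C(Br)C1(CC)OCCO1 | intermediate
24 | [1-(2-ethyl-1,3-dioxolan-2-yl)ethenyl]lithium | [Li]C(=C)C1(CC)OCCO1 | intermediate
25 | lithium bis[1-(2-ethyl-1,3-dioxolan-2-yl)ethenyl]cuprate | [Li+].C=C([Cu-]C(=C)C1(CC)OCCO1)C1(CC)OCCO1 | intermediate
26 | lithium (1S,4R,5R,6S)-4-[1-(2-ethyl-1,3-dioxolan-2-yl)ethenyl]-6-(6-methoxy-3,5-dimethyl-4-oxo-4H-pyran-2-yl)-1,3,6-trimethylbicyclo[3.1.0]hex-2-en-2-olate | [Li]OC1=C(C)[C@H](C(=C)C3(CC)OCCO3)[C@@H]2[C@@]1(C)[C@@]2(C)c4oc(OC)c(C)c(=O)c4C | intermediate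
27 | (1S,4R,5S,6S)-4-[1-(2-ethyl-1,3-dioxolan-2-yl)ethenyl]-6-(6-methoxy-3,5-dimethyl-4-oxo-4H-pyran-2-yl)-1,3,6-trimethylbicyclo[3.1.0]hex-2-en-2-yl trifluoromethanesulfonate | FC(F)(F)S(=O)(=O)OC1=C(C)[C@H](C(=C)C3(CC)OCCO3)[C@@H]2[C@@]1(C)[C@@]2(C)c4oc(OC)c(C)c(=O)c4C | intermediate
28 | 6-[(1S,4R,5R,6S)-4-[1-(2-ethyl-1,3-dioxolan-2-yl)ethenyl]-1,3,6-trimethylbicyclo[3.1.0]hex-2-en-6-yl]-2-methoxy-3,5-dimethyl-4H-pyran-4-one | C1=C(C)[C@H](C(=C)C3(CC)OCCO3)[C@@H]2[C@@]1(C)[C@@]2(C)c4oc(OC)c(C)c(=O)c4C | intermediate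
29 | 2-methoxy-3,5-dimethyl-6-[(1S,4R,5R,6S)-1,3,6-trimethyl-4-(3-oxopent-1-en-2-yl)bicyclo[3.1.0]hex-2-en-6-yl]-4H-pyran-4-one (CNP0260557.1) | C=C(C(=O)CC)[C@H]1C(C)=C[C@@]2(C)[C@@H]1[C@]2(C)c1oc(OC)c(C)c(=O)c1C | target

**Step count and risks**

Total step count: 14. Longest linear sequence: 12 steps (steps 1–10, 13 and 14); steps 11 and 12 make the side-chain fragment.

Steps most likely to fail:

1. Step 9. C4 may tilt toward the pyranone face during β,β-bonding, which puts the pyranone endo and leads into the series with opposite bridgehead configuration. Further light absorption by the product may cause apex epimerisation or rearrangement to phenols, and together with the wrong tilt this would lower the enantiomeric purity. Fallback: run the photorearrangement before the heterocycle exists. It sets out from ketone 10. Allylic oxidation with (C5H5NH)2Cr2O7 and t-BuOOH should give the 4-propanoyl dienone F1, a 4-acyl-3-methoxy dienone of the class on which this rearrangement is best documented. Irradiation at 366 nm should give the 6-propanoyl lumiketone F2, whose apex epimers can be separated. Me3SiOTf and Et3N should give the silyl enol ether F3 (the ring carbonyl has no enolisable hydrogen), and 2-methylpropanedioyl dichloride should give the hydroxypyranone F4. Methylation with MeOTf brings the sequence back to the route at compound 17.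

2. Step 4. Addition to the very hindered amide carbonyl may not take place, and deprotonation at the doubly allylic CH2 may compete. Fallback: remove the auxiliary with a small hydride and rebuild the ketone. It sets out from amide 8. Reduction with LiNH2BH3 should give the primary alcohol F5 and free the auxiliary, and Dess–Martin oxidation should give the aldehyde F6. Addition of EtMgBr should give the secondary alcohol F7 as a mixture of carbinol epimers, and a second Dess–Martin oxidation returns to the route at ketone 10.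

3. Step 13. Conjugate addition of the alpha-branched vinyl cuprate next to the cyclopropane may be slow. Electron transfer may open the cyclopropane, the vinyl metal may lose alkoxide by β-elimination on warming, and O-triflation may be incomplete. Fallback: bring in the side chain by 1,2-addition and move the oxygen by reductive transposition. It sets out from vinylogous ester 17 and uses the vinyllithium 24 premixed with CeCl3. 1,2-Addition to the ring carbonyl and a short, cold, dilute-acid work-up (Stork–Danheiser transposition) should give the cross-conjugated dienone F8 with the dioxolane intact. Condensation with 4-methylbenzenesulfonohydrazide should give the tosylhydrazone F9. Catecholborane, then NaOAc in warm chloroform, should reduce the C=N bond from the exo face. The allylic diazene then passes its hydrogen to C4 on the same face with loss of dinitrogen. This returns to the route at dioxolane 28, which is hydrolysed as in step 14.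

**Further compounds**
F1 | step 9 | (4S)-3-methoxy-2,4,5-trimethyl-4-propanoylcyclohexa-2,5-dien-1-one | O=C1C(C)=C(OC)[C@@](C)(C(=O)CC)C(C)=C1
F2 | step 9 | (1R,5S,6S)-4-methoxy-3,5,6-trimethyl-6-propanoylbicyclo[3.1.0]hex-3-en-2-one | O=C1C(C)=C(OC)[C@@]2(C)[C@@H]1[C@]2(C)C(=O)CC
F3 | step 9 | (1R,5S,6S)-4-methoxy-3,5,6-trimethyl-6-[(1Z)-1-(trimethylsilyloxy)prop-1-en-1-yl]bicyclo[3.1.0]hex-3-en-2-one | O=C1C(C)=C(OC)[C@@]2(C)[C@@H]1[C@]2(C)/C(O[Si](C)(C)C)=C/C
F4 | step 9 | (1R,5S,6S)-6-(4-hydroxy-3,5-dimethyl-2-oxo-2H-pyran-6-yl)-4-methoxy-3,5,6-trimethylbicyclo[3.1.0]hex-3-en-2-one | O=C1C(C)=C(OC)[C@@]2(C)[C@@H]1[C@]2(C)c3oc(=O)c(C)c(O)c3C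
F5 | step 4 | [(1R)-2-methoxy-1,3,6-trimethylcyclohexa-2,5-dien-1-yl]methanol | C1C(C)=C(OC)[C@@](C)(CO)C(C)=C1
F6 | step 4 | (1S)-2-methoxy-1,3,6-trimethylcyclohexa-2,5-diene-1-carbaldehyde | C1C(C)=C(OC)[C@@](C)(C=O)C(C)=C1
F7 | step 4 | 1-[(1R)-2-methoxy-1,3,6-trimethylcyclohexa-2,5-dien-1-yl]propan-1-ol (carbinol epimers) | C1C(C)=C(OC)[C@@](C)(C(O)CC)C(C)=C1
F8 | step 13 | (1S,5S,6S)-4-[1-(2-ethyl-1,3-dioxolan-2-yl)ethenyl]-6-(6-methoxy-3,5-dimethyl-4-oxo-4H-pyran-2-yl)-1,3,6-trimethylbicyclo[3.1.0]hex-3-en-2-one | O=C1C(C)=C(C(=C)C3(CC)OCCO3)[C@@H]2[C@@]1(C)[C@@]2(C)c4oc(OC)c(C)c(=O)c4C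
F9 | step 13 | 4-methylbenzenesulfonohydrazone of F8 (ring stereocentres as in F8, C=N geometry undefined) | Cc5ccc(cc5)S(=O)(=O)NN=C1C(C)=C(C(=C)C3(CC)OCCO3)[C@@H]2[C@@]1(C)[C@@]2(C)c4oc(OC)c(C)c(=O)c4C
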